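The cyclodecene ring is closed last at C2–C3 (germacrane numbering), the bond joining the allylic carbon of the C1=C10 olefin to the methylene attached to the C4–C5 oxirane. Both carbons are natively electrophilic (allylic alcohol, Sharpless epoxy alcohol), so C2 is polarity-reversed as a phenylsulfonyl-stabilised carbanion that displaces a triflate on C3 within an open chain already carrying all five stereocentres, the oxirane and the ester. The chain comes from an Evans syn aldol (C6, C7), a propargylboration (C8), two methylaluminations (both E-olefins) and a reagent-controlled epoxidation (C4, C5), because epoxidation of the finished ring is expected on the wrong face.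

Key step: step 15

Remark on numbering: ring carbons are numbered as in germacranes (C1=C10 olefin, methyl on C10; C4–C5 oxirane, methyl on C4; C6 carbinol; C7 isopropyl; C8 ester; C9 methylene). These locants are used for all intermediates. The C7 descriptor switches between R and S along the route only through CIP priorities; the centre is never touched after step 3.

Assumption: compounds 1, 5 and 16, allenylboronic acid pinacol ester and (R)-TRIP are purchased; 5 is otherwise one N-acylation away from (R)-4-benzyloxazolidin-2-one.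

Step 1
Reactants: 1 tert-butyldimethyl(prop-2-yn-1-yloxy)silane
Product: 3 (E)-4-(tert-butyldimethylsilyloxy)-3-methylbut-2-en-1-ol, via alkenyldimethylalane 2 (not isolated)
Conditions: Me3Al, Cp2ZrCl2 (cat.), CH2Cl2, 0 °C to rt; evaporate; n-BuLi, THF, −78 °C; (CH2O)n, −78 °C to rt
Reagents that add atoms: trimethylaluminium C[Al](C)C; paraformaldehyde (as formaldehyde) C=O
Why: Zirconium-catalysed methylalumination of the terminal alkyne (Negishi carboalumination) adds CH3 and Al syn with the methyl on the internal carbon, and the derived alanate captures formaldehyde with retention, so the trisubstituted olefin (later C4=C5) should form as the E isomer only.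

Step 2
Reactants: 3 (E)-4-(tert-butyldimethylsilyloxy)-3-methylbut-2-en-1-ol
Product: 4 (E)-4-(tert-butyldimethylsilyloxy)-3-methylbut-2-enal
Conditions: MnO2, CH2Cl2, rt
Reagents that add atoms: none
Why: Allylic oxidation with activated MnO2 stops at the aldehyde and should leave the E geometry and the silyl ether untouched.

Step 3
Reactants: 5 (R)-4-benzyl-3-(3-methylbutanoyl)oxazolidin-2-one; 4 (E)-4-(tert-butyldimethylsilyloxy)-3-methylbut-2-enal
Product: 7 syn-aldol imide (C6 S carbinol, C7 R isopropyl), via Z-boron enolate 6 (not isolated)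
Conditions: n-Bu2BOTf, i-Pr2NEt, CH2Cl2, 0 °C; then the aldehyde, −78 to 0 °C; pH 7 buffer, MeOH, H2O2
Reagents that add atoms: none
Why: Evans syn aldol: the (Z)-dibutylboron enolate reacts through a closed chair (Zimmerman–Traxler) transition state on the enolate face opposite the benzyl group of the (R)-auxiliary, which should set C7 (R) and C6 (S) in the required syn relationship.

Step 4
Reactants: 7 syn-aldol imide
Product: 8 C6 tert-butyldimethylsilyl ether of 7
Conditions: t-BuMe2SiOTf, 2,6-lutidine, CH2Cl2, −78 to 0 °C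
Reagents that add atoms: tert-butyldimethylsilyl triflate CC(C)(C)[Si](C)(C)OS(=O)(=O)C(F)(F)F
Why: Silyl ether formation with the silyl triflate and a hindered base protects the hindered C6 carbinol, blocks retro-aldol cleavage and installs the group that stays until the last step.

Step 5
Reactants: 8 silylated aldol imide
Product: 9 primary alcohol (C8 as CH2OH; C6 S, C7 S)
Conditions: LiBH4, MeOH (1 equiv), THF, 0 °C
Reagents that add atoms: none
Why: Hydride reduction of the exocyclic imide carbonyl with LiBH4 (reductive auxiliary removal) frees C8 as a primary alcohol without touching C7 and returns the oxazolidinone.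

Step 6
Reactants: 9 primary alcohol
Product: 10 aldehyde (C8 as CHO; C6 S, C7 R)
Conditions: Dess–Martin periodinane, CH2Cl2, 0 °C to rt
Reagents that add atoms: none
Why: Dess–Martin oxidation under non-basic conditions should give the α-branched aldehyde without epimerisation at C7 or β-elimination of the silyloxy group.

Step 7
Reactants: 10 aldehyde
Product: 11 homopropargylic alcohol (C8 R, C7 S, C6 S)
Conditions: allenylboronic acid pinacol ester, (R)-TRIP (10 mol%), 4 Å molecular sieves, toluene, 0 °C to rt
Reagents that add atoms: allenylboronic acid pinacol ester C=C=CB1OC(C)(C)C(C)(C)O1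
Why: Chiral-phosphoric-acid-catalysed propargylboration through a six-membered SE2' transition state should deliver the propargyl group to the Re face of the aldehyde, the face also preferred by Felkin–Anh addition with the C6 branch as the large group, so C8 is set R (syn to both the C7 isopropyl and the C6 oxygen) under matched reagent control.

Step 8
Reactants: 11 homopropargylic alcohol
Product: 13 (E)-allylic alcohol diol (C2 hydroxymethyl, C8–OH free), via alkenylalane aluminium alkoxide 12 (not isolated)
Conditions: Me3Al, Cp2ZrCl2, CH2Cl2, 0 °C to rt; evaporate; n-BuLi, THF, −78 °C; (CH2O)n, −78 °C to rt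
Reagents that add atoms: trimethylaluminium C[Al](C)C; paraformaldehyde (as formaldehyde) C=O
Why: A second Negishi carboalumination, tolerated by the free homopropargylic hydroxyl as its aluminium alkoxide, followed by formaldehyde capture of the alanate, should give the E-configured C1=C10 olefin with C2 as a hydroxymethyl group.

Step 9
Reactants: 13 diol
Product: 15 allylic phenyl sulfone (C2–SO2Ph, C8–OH free), via allylic mesylate 14 (not isolated)
Conditions: MsCl (1.05 equiv), Et3N, CH2Cl2, −40 °C; then PhSO2Na, n-Bu4NI (cat.), DMF, −40 °C to rt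
Reagents that add atoms: sodium benzenesulfinate [Na+].[O-]S(=O)c1ccccc1
Why: The primary allylic alcohol is mesylated much faster than the hindered secondary C8 carbinol, and SN2 S-alkylation of benzenesulfinate then gives the linear E-allyl sulfone that will stabilise the C2 carbanion.

Step 10
Reactants: 16 3-hydroxy-4-methoxybenzoic acid (isovanillic acid)
Product: 18 4-methoxy-3-(triisopropylsilyloxy)benzoic acid, via bis-silylated acid 17 (not isolated)
Conditions: i-Pr3SiCl, imidazole, DMF, rt; then K2CO3, MeOH/THF/H2O, rt; dilute aq. HCl to pH 3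
Reagents that add atoms: triisopropylsilyl chloride CC(C)[Si](Cl)(C(C)C)C(C)C
Why: Bis-silylation followed by selective hydrolysis of the labile silyl ester is the standard route to a phenol-protected hydroxybenzoic acid.

Step 11
Reactants: 15 hydroxy sulfone; 18 4-methoxy-3-(triisopropylsilyloxy)benzoic acid
Product: 19 C8 aryl ester
Conditions: dicyclohexylcarbodiimide, DMAP, CH2Cl2, rt
Reagents that add atoms: none
Why: Steglich esterification (carbodiimide activation, acyl transfer by DMAP) acylates the only free hydroxyl, C8–OH, with retention of configuration.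

Step 12
Reactants: 19 C8 aryl ester
Product: 20 primary allylic alcohol (C3–OH)
Conditions: HF·pyridine, pyridine, THF, 0 °C
Reagents that add atoms: none
Why: Selective desilylation with acidic fluoride cleaves the unhindered primary allylic silyl ether much faster than the hindered secondary C6 silyl ether or the aryl triisopropylsilyl ether.

Step 13
Reactants: 20 primary allylic alcohol
Product: 21 (4R,5R)-epoxy alcohol
Conditions: Ti(OiPr)4, diethyl (2S,3S)-(−)-tartrate, t-BuOOH, 4 Å molecular sieves, CH2Cl2, −20 °C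
Reagents that add atoms: tert-butyl hydroperoxide CC(C)(C)OO
Why: Sharpless asymmetric epoxidation of the primary E-allylic alcohol is reagent-controlled, the (−)-tartrate giving the (4R,5R)-oxirane (the antipode of the (2S,3S) sense of the (+)-tartrate), and only the olefin that carries the allylic hydroxyl reacts.

Step 14
Reactants: 21 epoxy alcohol
Product: 22 epoxy triflate (C3–OTf), used at once
Conditions: Tf2O, 2,6-lutidine, CH2Cl2, −78 °C; cold filtration through a short silica pad
Reagents that add atoms: triflic anhydride O=S(=O)(OS(=O)(=O)C(F)(F)F)C(F)(F)F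
Why: Triflation of the primary epoxy alcohol at low temperature puts the most reactive leaving group on C3, which cannot eliminate because the neighbouring C4 is quaternary.

Step 15
Reactants: 22 epoxy triflate
Product: 24 ten-membered C2 sulfone (mixture of C2 epimers), via C2-lithiated sulfone 23 (not isolated)
Conditions: LiN(SiMe3)2 (1.3 equiv), THF/HMPA (10:1), −78 to −40 °C; slow addition of 22 to the base, final concentration about 0.001 mol/L
Reagents that add atoms: none
Why: LiN(SiMe3)2 deprotonates the allylic sulfone at C2 and the resulting α-sulfonyl allyl carbanion displaces the primary triflate on C3 in an intramolecular SN2 reaction, the closest known reaction type being the sulfone-anion alkylation used to close medium and large terpenoid rings. The carbocycle closes in the 10-exo-tet mode. The only new stereocentre is the sulfonyl-bearing C2, which is uncontrolled and irrelevant because step 16 erases it, while C4 to C8 are untouched. The step needs attack at C3 rather than at the oxirane, α- rather than γ-alkylation of the allyl anion, and cyclisation rather than oligomerisation: the triflate is by far the best leaving group, C4 is quaternary and C5 is shielded, lithium sulfonyl allyl anions alkylate at the α-carbon, and slow addition at high dilution suppresses intermolecular reaction. The (E)-C1=C10 olefin and the trans-oxirane act as rigid elements that limit the conformations of the chain, and the aryl ester has no α-hydrogen and cannot be reached by C2 without a seven-membered ring containing the E-olefin.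

Step 16
Reactants: 24 ten-membered C2 sulfone
Product: 25 bis-silylated target
Conditions: Na(Hg) (5%), Na2HPO4, MeOH/THF, −20 °C
Reagents that add atoms: none
Why: Reductive desulfonylation with buffered sodium amalgam cleaves the allylic C–S bond by electron transfer, and the allyl anion should be protonated by methanol at the less substituted C2, keeping the E C1=C10 olefin, while oxirane, ester and silyl ethers are not reduced at −20 °C.

Step 17
Reactants: 25 bis-silylated target
Product: 26 target CNP0294356.1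
Conditions: n-Bu4NF, AcOH, THF, 0 °C to rt
Reagents that add atoms: none
Why: Fluoride-mediated desilylation buffered with acetic acid removes both silyl ethers without acyl migration from O8 to O6, Payne rearrangement or transannular opening of the acid-sensitive oxirane.

Compound list

1 | tert-butyldimethyl(prop-2-yn-1-yloxy)silane | C#CCO[Si](C)(C)C(C)(C)C | starting material
2 | (E)-[3-(tert-butyldimethylsilyloxy)-2-methylprop-1-en-1-yl]dimethylalane | C[Al](C)/C=C(\C)CO[Si](C)(C)C(C)(C)C | intermediate
3 | (E)-4-(tert-butyldimethylsilyloxy)-3-methylbut-2-en-1-ol | OC/C=C(\C)CO[Si](C)(C)C(C)(C)C | intermediate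
4 | (E)-4-(tert-butyldimethylsilyloxy)-3-methylbut-2-enal | O=C/C=C(\C)CO[Si](C)(C)C(C)(C)C | intermediate
5 | (R)-4-benzyl-3-(3-methylbutanoyl)oxazolidin-2-one | CC(C)CC(=O)N1[C@H](Cc2ccccc2)COC1=O | starting material
6 | (Z)-dibutylboron enolate of 5 | CCCCB(CCCC)O/C(=C\C(C)C)N1[C@H](Cc2ccccc2)COC1=O | intermediate
7 | (R)-4-benzyl-3-[(2R,3S,4E)-6-(tert-butyldimethylsilyloxy)-3-hydroxy-5-methyl-2-(propan-2-yl)hex-4-enoyl]oxazolidin-2-one (C7 R, C6 S) | CC(C)(C)[Si](C)(C)OC/C(C)=C/[C@H](O)[C@H](C(=O)N1[C@H](Cc2ccccc2)COC1=O)C(C)C | intermediate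
8 | (R)-4-benzyl-3-[(2R,3S,4E)-3,6-bis(tert-butyldimethylsilyloxy)-5-methyl-2-(propan-2-yl)hex-4-enoyl]oxazolidin-2-one | CC(C)(C)[Si](C)(C)OC/C(C)=C/[C@H](O[Si](C)(C)C(C)(C)C)[C@H](C(=O)N1[C@H](Cc2ccccc2)COC1=O)C(C)C | intermediate
9 | (2S,3S,4E)-3,6-bis(tert-butyldimethylsilyloxy)-5-methyl-2-(propan-2-yl)hex-4-en-1-ol | CC(C)(C)[Si](C)(C)OC/C(C)=C/[C@H](O[Si](C)(C)C(C)(C)C)[C@H](CO)C(C)C | intermediate
10 | (2R,3S,4E)-3,6-bis(tert-butyldimethylsilyloxy)-5-methyl-2-(propan-2-yl)hex-4-enal | CC(C)(C)[Si](C)(C)OC/C(C)=C/[C@H](O[Si](C)(C)C(C)(C)C)[C@H](C=O)C(C)C | intermediate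
11 | (4R,5S,6S,7E)-6,9-bis(tert-butyldimethylsilyloxy)-8-methyl-5-(propan-2-yl)non-7-en-1-yn-4-ol (C8 R, C7 S, C6 S) | C#CC[C@@H](O)[C@H](C(C)C)[C@@H](O[Si](C)(C)C(C)(C)C)/C=C(\C)CO[Si](C)(C)C(C)(C)C | intermediate
12 | (E)-alkenyldimethylalane from 11, with C8–O as its dimethylaluminium alkoxide | C[Al](C)/C=C(\C)C[C@@H](O[Al](C)C)[C@H](C(C)C)[C@@H](O[Si](C)(C)C(C)(C)C)/C=C(\C)CO[Si](C)(C)C(C)(C)C | intermediate
13 | (2E,5R,6S,7S,8E)-7,10-bis(tert-butyldimethylsilyloxy)-3,9-dimethyl-6-(propan-2-yl)deca-2,8-diene-1,5-diol | OC/C=C(\C)C[C@@H](O)[C@H](C(C)C)[C@@H](O[Si](C)(C)C(C)(C)C)/C=C(\C)CO[Si](C)(C)C(C)(C)C | intermediate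
14 | C1 (ring C2) methanesulfonate of 13 | CS(=O)(=O)OC/C=C(\C)C[C@@H](O)[C@H](C(C)C)[C@@H](O[Si](C)(C)C(C)(C)C)/C=C(\C)CO[Si](C)(C)C(C)(C)C | intermediate
15 | (2E,5R,6S,7S,8E)-7,10-bis(tert-butyldimethylsilyloxy)-3,9-dimethyl-1-(phenylsulfonyl)-6-(propan-2-yl)deca-2,8-dien-5-ol | O=S(=O)(c1ccccc1)C/C=C(\C)C[C@@H](O)[C@H](C(C)C)[C@@H](O[Si](C)(C)C(C)(C)C)/C=C(\C)CO[Si](C)(C)C(C)(C)C | intermediate
16 | 3-hydroxy-4-methoxybenzoic acid (isovanillic acid) | COc1ccc(C(=O)O)cc1O | starting material
17 | triisopropylsilyl 4-methoxy-3-(triisopropylsilyloxy)benzoate | COc1ccc(C(=O)O[Si](C(C)C)(C(C)C)C(C)C)cc1O[Si](C(C)C)(C(C)C)C(C)C | intermediate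
18 | 4-methoxy-3-(triisopropylsilyloxy)benzoic acid | COc1ccc(C(=O)O)cc1O[Si](C(C)C)(C(C)C)C(C)C | intermediate
19 | (2E,5R,6S,7S,8E)-7,10-bis(tert-butyldimethylsilyloxy)-3,9-dimethyl-1-(phenylsulfonyl)-6-(propan-2-yl)deca-2,8-dien-5-yl 4-methoxy-3-(triisopropylsilyloxy)benzoate | COc1ccc(C(=O)O[C@H](C/C(C)=C/CS(=O)(=O)c2ccccc2)[C@H](C(C)C)[C@@H](O[Si](C)(C)C(C)(C)C)/C=C(\C)CO[Si](C)(C)C(C)(C)C)cc1O[Si](C(C)C)(C(C)C)C(C)C | intermediate
20 | (2E,5R,6S,7S,8E)-7-(tert-butyldimethylsilyloxy)-10-hydroxy-3,9-dimethyl-1-(phenylsulfonyl)-6-(propan-2-yl)deca-2,8-dien-5-yl 4-methoxy-3-(triisopropylsilyloxy)benzoate | COc1ccc(C(=O)O[C@H](C/C(C)=C/CS(=O)(=O)c2ccccc2)[C@H](C(C)C)[C@@H](O[Si](C)(C)C(C)(C)C)/C=C(\C)CO)cc1O[Si](C(C)C)(C(C)C)C(C)C | intermediate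
21 | open-chain (4R,5R)-epoxy alcohol: (2E,5R,6S,7R)-7-(tert-butyldimethylsilyloxy)-7-[(2R,3R)-3-(hydroxymethyl)-3-methyloxiran-2-yl]-3-methyl-1-(phenylsulfonyl)-6-(propan-2-yl)hept-2-en-5-yl 4-methoxy-3-(triisopropylsilyloxy)benzoate | COc1ccc(C(=O)O[C@H](C/C(C)=C/CS(=O)(=O)c2ccccc2)[C@H](C(C)C)[C@@H](O[Si](C)(C)C(C)(C)C)[C@H]3O[C@]3(C)CO)cc1O[Si](C(C)C)(C(C)C)C(C)C | intermediate
22 | C3 trifluoromethanesulfonate of 21 | COc1ccc(C(=O)O[C@H](C/C(C)=C/CS(=O)(=O)c2ccccc2)[C@H](C(C)C)[C@@H](O[Si](C)(C)C(C)(C)C)[C@H]3O[C@]3(C)COS(=O)(=O)C(F)(F)F)cc1O[Si](C(C)C)(C(C)C)C(C)C | intermediate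
23 | C2-lithiated sulfone of 22 | [Li+].COc1ccc(C(=O)O[C@H](C/C(C)=C/[CH-]S(=O)(=O)c2ccccc2)[C@H](C(C)C)[C@@H](O[Si](C)(C)C(C)(C)C)[C@H]3O[C@]3(C)COS(=O)(=O)C(F)(F)F)cc1O[Si](C(C)C)(C(C)C)C(C)C | intermediate
24 | (1(10)E,4R,5R,6R,7S,8R)-6-(tert-butyldimethylsilyloxy)-4,5-epoxy-2-(phenylsulfonyl)germacr-1(10)-en-8-yl 4-methoxy-3-(triisopropylsilyloxy)benzoate (C2 epimers) | COc1ccc(C(=O)O[C@@H]2C/C(C)=C/C(S(=O)(=O)c4ccccc4)C[C@@]3(C)O[C@@H]3[C@H](O[Si](C)(C)C(C)(C)C)[C@H]2C(C)C)cc1O[Si](C(C)C)(C(C)C)C(C)C | intermediate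
25 | (1(10)E,4R,5R,6R,7S,8R)-6-(tert-butyldimethylsilyloxy)-4,5-epoxygermacr-1(10)-en-8-yl 4-methoxy-3-(triisopropylsilyloxy)benzoate | COc1ccc(C(=O)O[C@@H]2C/C(C)=C/CC[C@@]3(C)O[C@@H]3[C@H](O[Si](C)(C)C(C)(C)C)[C@H]2C(C)C)cc1O[Si](C(C)C)(C(C)C)C(C)C | intermediate
26 | (1(10)E,4R,5R,6R,7R,8R)-4,5-epoxy-6-hydroxygermacr-1(10)-en-8-yl 3-hydroxy-4-methoxybenzoate (CNP0294356.1) | COc1ccc(C(=O)O[C@@H]2C/C(C)=C/CC[C@@]3(C)O[C@@H]3[C@H](O)[C@H]2C(C)C)cc1O | target

Total step count: 17. Longest linear sequence: 16 steps (steps 1 to 9 and 11 to 17; step 10 prepares acid 18).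

Steps most likely to fail

Step 15 (ring closure). Intermolecular alkylation may outrun the medium-ring closure, displacement at the oxirane-flanked primary carbon may be slow, and the triflate may decompose before it reacts. The fallback sets out from 20 and returns at 24. Epoxidation of 20 under the titanium/tartrate conditions of step 13, but with diethyl (2R,3R)-(+)-tartrate, should give the (4S,5S)-epoxy alcohol F1. NaN(SiMe3)2 (2.2 equiv) in THF/HMPA at high dilution should then set up the Payne equilibrium with the terminal C3–C4 oxirane (inversion at C4). That oxirane is much the more reactive electrophile and should be opened at its unhindered CH2 (C3) by the C2 sulfonyl carbanion, again forming the C2–C3 bond, to give the macrocyclic (4R,5S)-diol F2. Selective mesylation of the secondary C5 hydroxyl (MsCl, Et3N, −20 °C) gives the mesylate F3, and DBU should close the oxirane by attack of the C4 alkoxide on C5 with inversion. The two inversions turn the (4S,5S)-oxirane of F1 into the (4R,5R)-oxirane of 24.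

Step 16 (desulfonylation). The allyl anion may be protonated at C10 (olefin shift to C1=C2), the olefin may isomerise from E to Z, the aryl ester may be cleaved by methoxide, or the anion may open the oxirane. The fallback sets out from 24 and returns at 25 and makes no new compound. It replaces electron transfer by palladium-catalysed allylic hydride substitution (PdCl2(dppp) (cat.), NaBH4, THF/i-PrOH, 0 °C): the allylic sulfone is ionised to a π-allyl palladium complex and hydride is delivered to the less substituted terminus C2, so no free allyl anion is formed, and the ester and the trisubstituted oxirane should tolerate borohydride at 0 °C.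

Step 7 (propargylboration). Facial selectivity at C8 may be poor if catalyst and substrate turn out mismatched, and addition to the hindered α-branched aldehyde may be slow. The fallback sets out from 10 and returns at 11. Zinc-mediated Barbier addition of 3-bromo-1-(trimethylsilyl)prop-1-yne (Zn, THF) should give the C8-epimeric silylalkynyl carbinols F4. Dess–Martin oxidation gives the β,γ-ynone F5, used directly. Corey–Bakshi–Shibata reduction with (S)-2-methyl-CBS-oxazaborolidine and BH3·SMe2 at −40 °C, which treats the branched C7 side as the large and the propargylic CH2 as the small substituent, should give the (8R)-carbinol F6. K2CO3 in MeOH then removes the alkynyl silane to give 11.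

Further compounds

F1 | step 15 | (4S,5S)-epoxy alcohol, diastereomer of 21 | COc1ccc(C(=O)O[C@H](C/C(C)=C/CS(=O)(=O)c2ccccc2)[C@H](C(C)C)[C@@H](O[Si](C)(C)C(C)(C)C)[C@@H]3O[C@@]3(C)CO)cc1O[Si](C(C)C)(C(C)C)C(C)C
F2 | step 15 | (1(10)E,4R,5S,6R,7S,8R)-6-(tert-butyldimethylsilyloxy)-4,5-dihydroxy-2-(phenylsulfonyl)germacr-1(10)-en-8-yl 4-methoxy-3-(triisopropylsilyloxy)benzoate (C2 epimers) | COc1ccc(C(=O)O[C@@H]2C/C(C)=C/C(S(=O)(=O)c4ccccc4)C[C@@](C)(O)[C@@H](O)[C@H](O[Si](C)(C)C(C)(C)C)[C@H]2C(C)C)cc1O[Si](C(C)C)(C(C)C)C(C)C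
F3 | step 15 | C5 methanesulfonate of F2 | COc1ccc(C(=O)O[C@@H]2C/C(C)=C/C(S(=O)(=O)c4ccccc4)C[C@@](C)(O)[C@@H](OS(C)(=O)=O)[C@H](O[Si](C)(C)C(C)(C)C)[C@H]2C(C)C)cc1O[Si](C(C)C)(C(C)C)C(C)C
F0 | step 16 | none | none
F4 | step 7 | 1-(trimethylsilyl) derivative of 11 as a mixture of C8 epimers | C[Si](C)(C)C#CCC(O)[C@H](C(C)C)[C@@H](O[Si](C)(C)C(C)(C)C)/C=C(\C)CO[Si](C)(C)C(C)(C)C
F5 | step 7 | (5R,6S,7E)-6,9-bis(tert-butyldimethylsilyloxy)-8-methyl-5-(propan-2-yl)-1-(trimethylsilyl)non-7-en-1-yn-4-one | C[Si](C)(C)C#CCC(=O)[C@H](C(C)C)[C@@H](O[Si](C)(C)C(C)(C)C)/C=C(\C)CO[Si](C)(C)C(C)(C)C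
F6 | step 7 | (4R,5S,6S,7E)-6,9-bis(tert-butyldimethylsilyloxy)-8-methyl-5-(propan-2-yl)-1-(trimethylsilyl)non-7-en-1-yn-4-ol | C[Si](C)(C)C#CC[C@@H](O)[C@H](C(C)C)[C@@H](O[Si](C)(C)C(C)(C)C)/C=C(\C)CO[Si](C)(C)C(C)(C)C
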